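**Abbreviations:** TBS = tert-butyldimethylsilyl, TBDPS = tert-butyldiphenylsilyl, TES = triethylsilyl, PMB = 4-methoxybenzyl.

**Assumption:** (R)-citronellic acid of ≥98% ee is purchased, and the transfer hydrogenation in step 9 follows the facial sense known for simple alkynyl ketones (alkynyl group as the directing π-substituent).

## Retrosynthetic overview

1. The target comes from its bis-silyl ether by desilylation. Both rings (cyclohexene and α-methylene lactone) close in one operation from an acyclic allenyl aldehyde, by a molybdenum-mediated [2+2+1] coupling of the aldehyde C=O, the inner allene C=C and CO (new bonds C3a–C7a, C3–C2 and C2–O1).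
2. The allenyl aldehyde comes from an (S)-allenyl angelate whose aldehyde is masked as a dioxolane. The allene comes from hydride SN2′ reduction of a 4-methoxy-2-ynol, and the carbinol center from asymmetric transfer hydrogenation of an ynone.
3. The ynone comes from a Weinreb amide that carries the tetrasubstituted olefin, made from a Z-enol triflate of a β-keto amide by Negishi coupling.
4. The β-keto amide comes from aldol addition and oxidation on the Weinreb amide of (R)-citronellic acid, which supplies the side-chain stereocenter; ozonolysis cuts its prenyl end to the primary alcohol.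
5. Ring order: no ring exists before step 13; carbocycle and lactone form together in that step.

## Route

Step 1
Reactants: 1 (R)-citronellic acid [(3R)-3,7-dimethyloct-6-enoic acid]
Product: 3 (3R)-N-methoxy-N,3,7-trimethyloct-6-enamide, via acyl imidazole 2 (not isolated)
Conditions: CDI, CH2Cl2, rt; then MeNHOMe·HCl, rt
Reagents that add atoms: N,O-dimethylhydroxylamine hydrochloride, CNOC.Cl
Why: Activation of the acid as its acyl imidazole and aminolysis gives the Weinreb amide (Weinreb amidation), which later serves as enolate precursor and as the acyl group for ketone synthesis, and the C3 stereocenter is not touched.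

Step 2
Reactants: 3 Weinreb amide of citronellic acid
Product: 5 (3R)-6-hydroxy-N-methoxy-N,3-dimethylhexanamide, via secondary ozonide 4 (not isolated)
Conditions: O3, CH2Cl2, −78 °C; then NaBH4, MeOH, −78 °C → rt
Reagents that add atoms: ozone, [O-][O+]=O
Why: Criegee ozonolysis of the only C=C bond with reductive work-up (NaBH4 reduces the ozonide but not the amide) shortens the chain to the primary alcohol.

Step 3
Reactants: 5 hydroxy amide
Product: 6 (3R)-6-[(tert-butyldiphenylsilyl)oxy]-N-methoxy-N,3-dimethylhexanamide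
Conditions: TBDPSCl, imidazole, CH2Cl2, rt
Reagents that add atoms: tert-butyl(chloro)diphenylsilane, CC(C)(C)[Si](Cl)(c1ccccc1)c1ccccc1
Why: Imidazole-promoted silylation of the primary alcohol gives an ether that withstands bases, hydrides and the later metal-mediated steps until the last step (silyl ether protection).

Step 4
Reactants: 6 silyl-protected Weinreb amide
Product: 8 (3R)-2-{2-[(tert-butyldimethylsilyl)oxy]-1-hydroxyethyl}-6-[(tert-butyldiphenylsilyl)oxy]-N-methoxy-N,3-dimethylhexanamide, via lithium enolate 7 (not isolated)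
Conditions: LiN(iPr)2, THF, −78 °C; then TBSOCH2CHO, −78 °C
Reagents that add atoms: (tert-butyldimethylsilyloxy)acetaldehyde, CC(C)(C)[Si](C)(C)OCC=O
Why: The lithium Z-enolate of the Weinreb amide adds to the aldehyde at low temperature (aldol addition); the two new stereocenters form unselectively but are both erased in steps 5 and 6.

Step 5
Reactants: 8 aldol adduct (diastereomer mixture)
Product: 9 (3R)-2-{[(tert-butyldimethylsilyl)oxy]acetyl}-6-[(tert-butyldiphenylsilyl)oxy]-N-methoxy-N,3-dimethylhexanamide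
Conditions: Dess–Martin periodinane, CH2Cl2, 0 °C → rt
Reagents that add atoms: none
Why: Dess–Martin oxidation turns the secondary alcohol into the β-keto amide without touching the silyl ethers; the epimerizable C2 center is removed in step 6.

Step 6
Reactants: 9 β-keto amide
Product: 11 (2Z)-4-[(TBS)oxy]-2-{(2R)-5-[(TBDPS)oxy]pentan-2-yl}-N-methoxy-N-methyl-3-{[(trifluoromethyl)sulfonyl]oxy}but-2-enamide, via sodium enolate 10 (not isolated)
Conditions: NaH, THF, 0 °C; then PhNTf2, 0 °C → rt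
Reagents that add atoms: N-phenylbis(trifluoromethanesulfonimide), O=S(=O)(N(c1ccccc1)S(=O)(=O)C(F)(F)F)C(F)(F)F
Why: Deprotonation between the two carbonyls gives a sodium-chelated enolate, and its O-sulfonylation fixes the olefin geometry with the triflate cis to the amide carbonyl (chelation-controlled Z-selective enol triflate formation).

Step 7
Reactants: 11 Z-enol triflate
Product: 12 (2E)-4-[(TBS)oxy]-2-{(2R)-5-[(TBDPS)oxy]pentan-2-yl}-3-(1,3-dioxolan-2-ylmethyl)-N-methoxy-N-methylbut-2-enamide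
Conditions: BrZnCH2(1,3-dioxolan-2-yl) (2 equiv), PdCl2(dppf) (5 mol %), THF, 60 °C
Reagents that add atoms: (1,3-dioxolan-2-ylmethyl)zinc bromide, Br[Zn]CC1OCCO1
Why: Negishi sp3–sp2 cross-coupling replaces the triflate with retention of olefin geometry, so the masked-aldehyde arm sits cis to the amide carbon and the silyloxymethyl group cis to the sec-alkyl group, as the ring closure needs.

Step 8
Reactants: 12 acetal-bearing unsaturated Weinreb amide
Product: 13 (5E)-7-[(TBS)oxy]-5-{(2R)-5-[(TBDPS)oxy]pentan-2-yl}-6-(1,3-dioxolan-2-ylmethyl)-1-methoxyhept-5-en-2-yn-4-one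
Conditions: HC≡CCH2OMe, n-BuLi, THF, −78 °C; then 12, −78 → 0 °C
Reagents that add atoms: 3-methoxyprop-1-yne, C#CCOC
Why: Weinreb ketone synthesis: the lithium acetylide adds once to the N-methoxy-N-methyl amide, because the chelated tetrahedral adduct collapses to the ynone only on quench.

Step 9
Reactants: 13 ynone
Product: 14 (4S,5E)-7-[(TBS)oxy]-5-{(2R)-5-[(TBDPS)oxy]pentan-2-yl}-6-(1,3-dioxolan-2-ylmethyl)-1-methoxyhept-5-en-2-yn-4-ol
Conditions: Ru[(R,R)-TsDPEN](p-cymene) (2 mol %), iPrOH, rt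
Reagents that add atoms: none
Why: Noyori asymmetric transfer hydrogenation of an alkynyl ketone sets the (4S) carbinol center under catalyst control, the alkynyl group being the directing π-substituent and the twisted tetrasubstituted alkenyl group acting as the bulky alkyl partner.

Step 10
Reactants: 14 propargylic alcohol
Product: 15 (4S,5E)-7-[(TBS)oxy]-5-{(2R)-5-[(TBDPS)oxy]pentan-2-yl}-6-(1,3-dioxolan-2-ylmethyl)hepta-1,2,5-trien-4-ol
Conditions: LiAlH4, THF, 0 → 65 °C
Reagents that add atoms: none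
Why: Alkoxide-directed trans-hydroalumination puts hydride on the proximal alkyne carbon and aluminium on the distal one, and 1,2-elimination of the methoxide then gives the terminal allene without touching the carbinol center (SN2′-type hydride reduction of a 4-alkoxy-2-yn-1-ol).

Step 11
Reactants: 15 allenyl carbinol
Product: 16 (4S,5E)-7-[(TBS)oxy]-5-{(2R)-5-[(TBDPS)oxy]pentan-2-yl}-6-(1,3-dioxolan-2-ylmethyl)hepta-1,2,5-trien-4-yl (2Z)-2-methylbut-2-enoate
Conditions: angelic acid, 2,4,6-Cl3C6H2COCl, Et3N, toluene, rt; then 15, 80 °C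
Reagents that add atoms: angelic acid [(2Z)-2-methylbut-2-enoic acid], C/C=C(/C)C(=O)O
Why: Yamaguchi esterification through the 2,4,6-trichlorobenzoyl mixed anhydride acylates the hindered secondary alcohol with retention at C4 and, run without DMAP, does not isomerize the Z (angelate) double bond to the E (tiglate) form.

Step 12
Reactants: 16 allenyl angelate acetal
Product: 18 (4S,5E)-7-[(TBS)oxy]-5-{(2R)-5-[(TBDPS)oxy]pentan-2-yl}-6-(2-oxoethyl)hepta-1,2,5-trien-4-yl (2Z)-2-methylbut-2-enoate, via collidinium salt 17 (not isolated)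
Conditions: TESOTf, 2,4,6-collidine, CH2Cl2, 0 °C; then H2O
Reagents that add atoms: water, O
Why: Silyl triflate–collidine acetal cleavage opens the dioxolane to a pyridinium-type intermediate that water hydrolyses under nearly neutral conditions, freeing the β,γ-unsaturated aldehyde without acid that could move the double bond into conjugation or ionize the allylic ester.

Step 13
Reactants: 18 allenyl aldehyde
Product: 19 (3aR,4S,7aR)-6-{[(TBS)oxy]methyl}-5-{(2R)-5-[(TBDPS)oxy]pentan-2-yl}-3-methylidene-2-oxo-2,3,3a,4,7,7a-hexahydro-1-benzofuran-4-yl (2Z)-2-methylbut-2-enoate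
Conditions: Mo(CO)6 (1.2 equiv), DMSO (5 equiv), toluene, 100 °C
Reagents that add atoms: molybdenum hexacarbonyl, [Mo].[C-]#[O+].[C-]#[O+].[C-]#[O+].[C-]#[O+].[C-]#[O+].[C-]#[O+]
Why: In this hetero-Pauson–Khand-type [2+2+1] cyclocarbonylation, zerovalent molybdenum couples the aldehyde C=O with the inner allene C=C (new C3a–C7a bond, six-membered ring), and CO insertion with C–O reductive elimination closes the cis-fused α-methylene lactone in the same operation; the angelate, held pseudoaxial by 1,2-allylic strain against the sec-alkyl group, makes the new C–C bond form anti to it, so C3a (R) and C7a (R) follow from C4 (S).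

Step 14
Reactants: 19 bicyclic bis-silyl ether
Product: 20 (3aR,4S,7aR)-6-(hydroxymethyl)-5-[(2R)-5-hydroxypentan-2-yl]-3-methylidene-2-oxo-2,3,3a,4,7,7a-hexahydro-1-benzofuran-4-yl (2Z)-2-methylbut-2-enoate
Conditions: HF·pyridine, pyridine, THF, 0 °C → rt
Reagents that add atoms: none
Why: Fluoride cleaves both primary silyl ethers (Si–F bond formation) in a buffered, non-basic medium that leaves the α-methylene lactone, the angelate and all four stereocenters untouched.

## Compound list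

1 | (R)-citronellic acid, (3R)-3,7-dimethyloct-6-enoic acid | OC(=O)C[C@H](C)CCC=C(C)C | starting material
2 | (3R)-1-(1H-imidazol-1-yl)-3,7-dimethyloct-6-en-1-one (acyl imidazole) | O=C(C[C@H](C)CCC=C(C)C)n1ccnc1 | intermediate
3 | (3R)-N-methoxy-N,3,7-trimethyloct-6-enamide | CON(C)C(=O)C[C@H](C)CCC=C(C)C | intermediate
4 | (3R)-5-(5,5-dimethyl-1,2,4-trioxolan-3-yl)-N-methoxy-N,3-dimethylpentanamide (secondary ozonide, ring carbon unassigned) | CON(C)C(=O)C[C@H](C)CCC1OOC(C)(C)O1 | intermediate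
5 | (3R)-6-hydroxy-N-methoxy-N,3-dimethylhexanamide | CON(C)C(=O)C[C@H](C)CCCO | intermediate
6 | (3R)-6-[(tert-butyldiphenylsilyl)oxy]-N-methoxy-N,3-dimethylhexanamide | CON(C)C(=O)C[C@H](C)CCCO[Si](c1ccccc1)(c1ccccc1)C(C)(C)C | intermediate
7 | lithium (Z)-enolate of 6 | CON(C)/C(O[Li])=C/[C@H](C)CCCO[Si](c1ccccc1)(c1ccccc1)C(C)(C)C | intermediate
8 | (3R)-2-{2-[(tert-butyldimethylsilyl)oxy]-1-hydroxyethyl}-6-[(tert-butyldiphenylsilyl)oxy]-N-methoxy-N,3-dimethylhexanamide (mixture at C2 and the carbinol carbon) | CON(C)C(=O)C([C@H](C)CCCO[Si](c1ccccc1)(c1ccccc1)C(C)(C)C)C(O)CO[Si](C)(C)C(C)(C)C | intermediate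
9 | (3R)-2-{[(tert-butyldimethylsilyl)oxy]acetyl}-6-[(tert-butyldiphenylsilyl)oxy]-N-methoxy-N,3-dimethylhexanamide (C2 epimers) | CON(C)C(=O)C([C@H](C)CCCO[Si](c1ccccc1)(c1ccccc1)C(C)(C)C)C(=O)CO[Si](C)(C)C(C)(C)C | intermediate
10 | sodium (Z)-enolate of 9 (chelated) | CON(C)C(=O)/C(=C(\O[Na])CO[Si](C)(C)C(C)(C)C)[C@H](C)CCCO[Si](c1ccccc1)(c1ccccc1)C(C)(C)C | intermediate
11 | (2Z)-4-[(TBS)oxy]-2-{(2R)-5-[(TBDPS)oxy]pentan-2-yl}-N-methoxy-N-methyl-3-{[(trifluoromethyl)sulfonyl]oxy}but-2-enamide | CON(C)C(=O)/C(=C(\OS(=O)(=O)C(F)(F)F)CO[Si](C)(C)C(C)(C)C)[C@H](C)CCCO[Si](c1ccccc1)(c1ccccc1)C(C)(C)C | intermediate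
12 | (2E)-4-[(TBS)oxy]-2-{(2R)-5-[(TBDPS)oxy]pentan-2-yl}-3-(1,3-dioxolan-2-ylmethyl)-N-methoxy-N-methylbut-2-enamide | CON(C)C(=O)/C(=C(\CC1OCCO1)CO[Si](C)(C)C(C)(C)C)[C@H](C)CCCO[Si](c1ccccc1)(c1ccccc1)C(C)(C)C | intermediate
13 | (5E)-7-[(TBS)oxy]-5-{(2R)-5-[(TBDPS)oxy]pentan-2-yl}-6-(1,3-dioxolan-2-ylmethyl)-1-methoxyhept-5-en-2-yn-4-one | COCC#CC(=O)/C(=C(\CC1OCCO1)CO[Si](C)(C)C(C)(C)C)[C@H](C)CCCO[Si](c1ccccc1)(c1ccccc1)C(C)(C)C | intermediate
14 | (4S,5E)-7-[(TBS)oxy]-5-{(2R)-5-[(TBDPS)oxy]pentan-2-yl}-6-(1,3-dioxolan-2-ylmethyl)-1-methoxyhept-5-en-2-yn-4-ol | COCC#C[C@H](O)/C(=C(\CC1OCCO1)CO[Si](C)(C)C(C)(C)C)[C@H](C)CCCO[Si](c1ccccc1)(c1ccccc1)C(C)(C)C | intermediate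
15 | (4S,5E)-7-[(TBS)oxy]-5-{(2R)-5-[(TBDPS)oxy]pentan-2-yl}-6-(1,3-dioxolan-2-ylmethyl)hepta-1,2,5-trien-4-ol | C=C=C[C@H](O)/C(=C(\CC1OCCO1)CO[Si](C)(C)C(C)(C)C)[C@H](C)CCCO[Si](c1ccccc1)(c1ccccc1)C(C)(C)C | intermediate
16 | (4S,5E)-7-[(TBS)oxy]-5-{(2R)-5-[(TBDPS)oxy]pentan-2-yl}-6-(1,3-dioxolan-2-ylmethyl)hepta-1,2,5-trien-4-yl (2Z)-2-methylbut-2-enoate | C=C=C[C@H](OC(=O)/C(C)=C\C)/C(=C(\CC1OCCO1)CO[Si](C)(C)C(C)(C)C)[C@H](C)CCCO[Si](c1ccccc1)(c1ccccc1)C(C)(C)C | intermediate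
17 | 2,4,6-trimethylpyridinium salt of 16 in which the opened acetal carbon carries the collidine nitrogen and a 2-(triethylsilyloxy)ethoxy group, triflate counter-ion (new carbon unassigned) | C=C=C[C@H](OC(=O)/C(C)=C\C)/C(=C(\CC(OCCO[Si](CC)(CC)CC)[n+]1c(C)cc(C)cc1C)CO[Si](C)(C)C(C)(C)C)[C@H](C)CCCO[Si](c1ccccc1)(c1ccccc1)C(C)(C)C.[O-]S(=O)(=O)C(F)(F)F | intermediate
18 | (4S,5E)-7-[(TBS)oxy]-5-{(2R)-5-[(TBDPS)oxy]pentan-2-yl}-6-(2-oxoethyl)hepta-1,2,5-trien-4-yl (2Z)-2-methylbut-2-enoate | C=C=C[C@H](OC(=O)/C(C)=C\C)/C(=C(\CC=O)CO[Si](C)(C)C(C)(C)C)[C@H](C)CCCO[Si](c1ccccc1)(c1ccccc1)C(C)(C)C | intermediate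
19 | (3aR,4S,7aR)-6-{[(TBS)oxy]methyl}-5-{(2R)-5-[(TBDPS)oxy]pentan-2-yl}-3-methylidene-2-oxo-2,3,3a,4,7,7a-hexahydro-1-benzofuran-4-yl (2Z)-2-methylbut-2-enoate | C=C1C(=O)O[C@@H]2CC(CO[Si](C)(C)C(C)(C)C)=C([C@H](C)CCCO[Si](c3ccccc3)(c3ccccc3)C(C)(C)C)[C@@H](OC(=O)/C(C)=C\C)[C@H]12 | intermediate
20 | (3aR,4S,7aR)-6-(hydroxymethyl)-5-[(2R)-5-hydroxypentan-2-yl]-3-methylidene-2-oxo-2,3,3a,4,7,7a-hexahydro-1-benzofuran-4-yl (2Z)-2-methylbut-2-enoate (CNP0106570.2) | C=C1C(=O)O[C@@H]2CC(CO)=C([C@H](C)CCCO)[C@@H](OC(=O)/C(C)=C\C)[C@H]12 | target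

## Step count and risks

Total step count: 14. Longest linear sequence: 14 (the route is fully linear from 1).

The three steps most likely to fail:

**Step 13 (ring-forming cyclocarbonylation).** The allylic, allene-adjacent angelate may be ionized by low-valent molybdenum, and the skipped enal may isomerize before it cyclizes. The fallback sets out from allenol 15 and carries the carbinol through the ring-forming step as an ether, with the ester introduced afterwards. NaH, PMBCl and Bu4NI give the (4S,5E) 4-methoxybenzyl ether of 15 F1. TESOTf and 2,4,6-collidine, then water, give the corresponding ether aldehyde F2. Ru3(CO)12 (5 mol %) under CO (20 atm, dioxane, 120 °C) closes both rings to the bicyclic ether lactone F3. DDQ in CH2Cl2 with pH 7 buffer frees the bicyclic alcohol F4. Yamaguchi angeloylation of F4, as in step 11, comes back to the route at 19.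

**Step 7 (sp3–sp2 Negishi coupling at a fully substituted, hindered enol triflate).** The coupling may be slow, and the β,β-dialkoxyalkyl zinc reagent may eliminate. The fallback sets out from triflate 11 and builds the two-carbon arm by sp2–sp2 coupling followed by functional-group adjustment. Suzuki coupling with vinylboronic acid pinacol ester (Pd(PPh3)4, K3PO4, dioxane/H2O) gives the (2E) dienamide F5. 9-BBN, then NaBO3, hydroborates only the terminal vinyl group to give the homoallylic alcohol F6. Dess–Martin oxidation gives the aldehyde F7. Acetalization with 1,2-bis(trimethylsilyloxy)ethane and catalytic TMSOTf at −78 °C comes back to the route at 12.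

**Step 10 (hydride SN2′ reduction with a methoxide leaving group).** Hot LiAlH4 may over-reduce the allenyl carbinol or cleave the allylic TBS ether. The fallback sets out from Weinreb amide 12 and makes the allene by one-carbon homologation of a terminal alkyne. LiC≡CSiMe3 gives the silyl ynone F8. The same transfer hydrogenation as in step 9 gives the silyl propargylic alcohol F9. K2CO3 in MeOH gives the terminal alkyne F10. Crabbé homologation (CuI, (CH2O)n, Cy2NH, dioxane, 100 °C) comes back to the route at 15.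

## Further compounds

F1 | step 13 | (4S,5E)-7-[(TBS)oxy]-5-{(2R)-5-[(TBDPS)oxy]pentan-2-yl}-6-(1,3-dioxolan-2-ylmethyl)hepta-1,2,5-trien-4-yl 4-methoxybenzyl ether | C=C=C[C@H](OCc1ccc(OC)cc1)/C(=C(\CC1OCCO1)CO[Si](C)(C)C(C)(C)C)[C@H](C)CCCO[Si](c1ccccc1)(c1ccccc1)C(C)(C)C
F2 | step 13 | (4S,5E)-7-[(TBS)oxy]-5-{(2R)-5-[(TBDPS)oxy]pentan-2-yl}-6-(2-oxoethyl)hepta-1,2,5-trien-4-yl 4-methoxybenzyl ether | C=C=C[C@H](OCc1ccc(OC)cc1)/C(=C(\CC=O)CO[Si](C)(C)C(C)(C)C)[C@H](C)CCCO[Si](c1ccccc1)(c1ccccc1)C(C)(C)C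
F3 | step 13 | (3aR,4S,7aR)-6-{[(TBS)oxy]methyl}-5-{(2R)-5-[(TBDPS)oxy]pentan-2-yl}-4-[(4-methoxybenzyl)oxy]-3-methylidene-3a,4,7,7a-tetrahydro-1-benzofuran-2(3H)-one | C=C1C(=O)O[C@@H]2CC(CO[Si](C)(C)C(C)(C)C)=C([C@H](C)CCCO[Si](c3ccccc3)(c3ccccc3)C(C)(C)C)[C@@H](OCc3ccc(OC)cc3)[C@H]12
F4 | step 13 | (3aS,4S,7aR)-6-{[(TBS)oxy]methyl}-5-{(2R)-5-[(TBDPS)oxy]pentan-2-yl}-4-hydroxy-3-methylidene-3a,4,7,7a-tetrahydro-1-benzofuran-2(3H)-one | C=C1C(=O)O[C@@H]2CC(CO[Si](C)(C)C(C)(C)C)=C([C@H](C)CCCO[Si](c3ccccc3)(c3ccccc3)C(C)(C)C)[C@@H](O)[C@H]12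
F5 | step 7 | (2E)-3-{[(TBS)oxy]methyl}-2-{(2R)-5-[(TBDPS)oxy]pentan-2-yl}-N-methoxy-N-methylpenta-2,4-dienamide | CON(C)C(=O)/C(=C(\C=C)CO[Si](C)(C)C(C)(C)C)[C@H](C)CCCO[Si](c1ccccc1)(c1ccccc1)C(C)(C)C
F6 | step 7 | (2E)-3-{[(TBS)oxy]methyl}-2-{(2R)-5-[(TBDPS)oxy]pentan-2-yl}-5-hydroxy-N-methoxy-N-methylpent-2-enamide | CON(C)C(=O)/C(=C(\CCO)CO[Si](C)(C)C(C)(C)C)[C@H](C)CCCO[Si](c1ccccc1)(c1ccccc1)C(C)(C)C
F7 | step 7 | (2E)-3-{[(TBS)oxy]methyl}-2-{(2R)-5-[(TBDPS)oxy]pentan-2-yl}-N-methoxy-N-methyl-5-oxopent-2-enamide | CON(C)C(=O)/C(=C(\CC=O)CO[Si](C)(C)C(C)(C)C)[C@H](C)CCCO[Si](c1ccccc1)(c1ccccc1)C(C)(C)C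
F8 | step 10 | (4E)-6-[(TBS)oxy]-4-{(2R)-5-[(TBDPS)oxy]pentan-2-yl}-5-(1,3-dioxolan-2-ylmethyl)-1-(trimethylsilyl)hex-4-en-1-yn-3-one | C[Si](C)(C)C#CC(=O)/C(=C(\CC1OCCO1)CO[Si](C)(C)C(C)(C)C)[C@H](C)CCCO[Si](c1ccccc1)(c1ccccc1)C(C)(C)C
F9 | step 10 | (3R,4E)-6-[(TBS)oxy]-4-{(2R)-5-[(TBDPS)oxy]pentan-2-yl}-5-(1,3-dioxolan-2-ylmethyl)-1-(trimethylsilyl)hex-4-en-1-yn-3-ol (same spatial arrangement as 14; descriptor changes because of silicon) | C[Si](C)(C)C#C[C@H](O)/C(=C(\CC1OCCO1)CO[Si](C)(C)C(C)(C)C)[C@H](C)CCCO[Si](c1ccccc1)(c1ccccc1)C(C)(C)C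
F10 | step 10 | (3S,4E)-6-[(TBS)oxy]-4-{(2R)-5-[(TBDPS)oxy]pentan-2-yl}-5-(1,3-dioxolan-2-ylmethyl)hex-4-en-1-yn-3-ol | C#C[C@H](O)/C(=C(\CC1OCCO1)CO[Si](C)(C)C(C)(C)C)[C@H](C)CCCO[Si](c1ccccc1)(c1ccccc1)C(C)(C)C
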